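**Plan**
- Retrosynthesis: after the two O–Si bonds, the ring bonds C1–C2 and C3–C4 of the quinone ring are cut together. This leaves a mirror-symmetric 3,6-disilyloxyphthaloyl cobalt metallacycle (from a benzocyclobutenedione) and a terminal alkyne that already bears the complete chiral ester side chain. The alkyne is then cut at the ester C–O bond and at the carbinol C–H bond (alkynyl ketone).
- Enabling feature: in the quinone ring the C2=C3 bond carries only the side chain and one hydrogen and lies between the carbonyl carbons C1 and C4, which sit on a benzo ring whose C5 and C8 oxygens are identical. C2=C3 is therefore a masked terminal alkyne and C1/C8a/C4a/C4 a symmetric phthaloyl unit, so no regiochemistry has to be controlled.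
- Forward order: the benzo ring is bought and the four-membered dione ring is fused to it (aryne [2+2], benzylic oxidation). The alkyne ester is assembled from two acids. The quinone ring is formed by cobalt-mediated annulation, and desilylation ends the route.
- Stereochemistry: the single stereocentre (R) comes from asymmetric transfer hydrogenation of an alkynyl ketone and is never again part of a bond that is made or broken.

Key step: step 14

Remark: 5,8-dihydroxy-1,4-naphthoquinones are rapidly interconverting tautomers, so 27 is written as the tautomer of the target SMILES; compounds 1, 2, 11, 12, 16, 19 and ClCo(PPh3)3 are taken as commercial; in the SMILES of the cobalt compounds each ligand-to-cobalt donor bond is written charge-separated (positive charge on the donor N or P, the balancing negative charge on cobalt), the complexes being neutral.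

**Step 1**
Reactants: 1 2-bromo-1,4-dimethoxybenzene; 2 1,1-diethoxyethene
Product: 4 7,7-diethoxy-2,5-dimethoxybicyclo[4.2.0]octa-1,3,5-triene, via 3,6-dimethoxybenzyne 3 (not isolated)
Conditions: NaNH2, excess 2, THF, reflux
Reagents that add atoms: none
Why: Deprotonation of C3–H of 1 (between Br and OMe) and loss of bromide should give the symmetrical aryne 3, which the electron-rich ketene acetal traps in a polar stepwise [2+2] cycloaddition (aryne–ketene acetal route to benzocyclobutenone acetals), the symmetry of 3 leaving no regiochemical question.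

**Step 2**
Reactants: 4 7,7-diethoxy-2,5-dimethoxybicyclo[4.2.0]octa-1,3,5-triene
Product: 5 8,8-dibromo-7,7-diethoxy-2,5-dimethoxybicyclo[4.2.0]octa-1,3,5-triene
Conditions: NBS (2.2 equiv), (PhCO2)2 (cat.), CCl4, reflux
Reagents that add atoms: N-bromosuccinimide, O=C1CCC(=O)N1Br
Why: Wohl–Ziegler radical bromination should occur twice at the only benzylic sp3 carbon (the cyclobutene CH2), as is known for benzocyclobutenone acetals, the radical conditions in a non-polar solvent disfavouring ionic bromination of the dimethoxyarene ring.

**Step 3**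
Reactants: 5 8,8-dibromo-7,7-diethoxy-2,5-dimethoxybicyclo[4.2.0]octa-1,3,5-triene
Product: 6 3,6-dimethoxybenzocyclobutene-1,2-dione
Conditions: 50% aq. H2SO4, THF, 40 °C
Reagents that add atoms: water, O
Why: Acid hydrolysis of the acetal and of the benzylic gem-dibromide (both ionise to oxygen- or aryl-stabilised cations that water captures) should unmask the two carbonyl groups of the benzocyclobutenedione.

**Step 4**
Reactants: 6 3,6-dimethoxybenzocyclobutene-1,2-dione
Product: 7 3,6-dihydroxybenzocyclobutene-1,2-dione
Conditions: BBr3, CH2Cl2, −78 °C to rt; then H2O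
Reagents that add atoms: none
Why: Lewis-acid cleavage of aryl methyl ethers with BBr3, helped by chelation of boron between each ether oxygen and its neighbouring carbonyl, removes the robust methyl groups before any sensitive functionality is present.

**Step 5**
Reactants: 7 3,6-dihydroxybenzocyclobutene-1,2-dione
Product: 8 3,6-bis(tert-butyldimethylsilyloxy)benzocyclobutene-1,2-dione
Conditions: TBSCl, imidazole, DMF, rt
Reagents that add atoms: tert-butyldimethylsilyl chloride, CC(C)(C)[Si](C)(C)Cl
Why: Standard silylation of phenols installs groups that fluoride can remove at the end without strong acid, base or oxidant.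

**Step 6**
Reactants: 8 3,6-bis(tert-butyldimethylsilyloxy)benzocyclobutene-1,2-dione
Product: 10 chloro(dimethylglyoxime)(pyridine)[3,6-bis(tert-butyldimethylsilyloxy)phthaloyl]cobalt, via chlorobis(triphenylphosphine)phthaloylcobalt complex 9 (not isolated)
Conditions: ClCo(PPh3)3, PhCl, rt; then dimethylglyoxime, pyridine, rt
Reagents that add atoms: chlorotris(triphenylphosphine)cobalt, Cl[Co-3]([P+](c1ccccc1)(c1ccccc1)c1ccccc1)([P+](c1ccccc1)(c1ccccc1)c1ccccc1)[P+](c1ccccc1)(c1ccccc1)c1ccccc1; dimethylglyoxime, CC(=NO)C(C)=NO; pyridine, c1ccncc1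
Why: Oxidative addition of the strained C(=O)–C(=O) bond to monovalent cobalt should give the five-membered phthaloyl complex 9 of trivalent cobalt, and exchange of both phosphines for dimethylglyoxime and pyridine the air-stable octahedral complex 10 (known preparation of phthaloylcobalt complexes from benzocyclobutenediones).

**Step 7**
Reactants: 11 2-bromo-3-methylbut-2-ene; 12 oxirane
Product: 14 3,4-dimethylpent-3-en-1-ol, via (3-methylbut-2-en-2-yl)magnesium bromide 13 (not isolated)
Conditions: Mg, THF, reflux; then CuI (5 mol %), 12, −30 °C to rt; aq. NH4Cl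
Reagents that add atoms: none
Why: Grignard formation from the vinylic bromide and copper-catalysed SN2 opening of oxirane add the two-carbon chain to the tetrasubstituted alkene, whose substitution pattern allows no E/Z isomers.

**Step 8**
Reactants: 14 3,4-dimethylpent-3-en-1-ol
Product: 15 3,4-dimethylpent-3-enoic acid
Conditions: TEMPO (cat.), PhI(OAc)2 (2.2 equiv), MeCN/H2O, rt
Reagents that add atoms: water, O
Why: Oxoammonium-catalysed oxidation takes the primary alcohol through the aldehyde hydrate to the acid under nearly neutral conditions, so the β,γ-double bond should not be drawn into conjugation.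

**Step 9**
Reactants: 16 4-methylpent-3-enoic acid
Product: 18 N-methoxy-N,4-dimethylpent-3-enamide, via 1-(4-methylpent-3-enoyl)imidazole 17 (not isolated)
Conditions: 1,1'-carbonyldiimidazole, CH2Cl2, rt; then MeNHOMe·HCl, rt
Reagents that add atoms: N,O-dimethylhydroxylamine hydrochloride, CNOC.Cl
Why: Activation of the acid as its acyl imidazole and aminolysis (Weinreb amide formation) proceed without strong base, so the β,γ-alkene stays in place.

**Step 10**
Reactants: 18 N-methoxy-N,4-dimethylpent-3-enamide; 19 ethynyltrimethylsilane
Product: 21 6-methyl-1-(trimethylsilyl)hept-5-en-1-yn-3-one, via lithium (trimethylsilyl)acetylide 20 (not isolated)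
Conditions: 19, n-BuLi, THF, −78 °C; then 18, −78 to 0 °C; aq. NH4Cl
Reagents that add atoms: none
Why: Weinreb ketone synthesis, in which the lithium acetylide adds once and the chelated tetrahedral adduct survives until the quench, where it collapses to the alkynyl ketone.

**Step 11**
Reactants: 21 6-methyl-1-(trimethylsilyl)hept-5-en-1-yn-3-one
Product: 22 (R)-6-methyl-1-(trimethylsilyl)hept-5-en-1-yn-3-ol
Conditions: Ru[(R,R)-TsNCHPhCHPhNH](p-cymene) (2 mol %), i-PrOH, rt
Reagents that add atoms: none
Why: Noyori asymmetric transfer hydrogenation of an alkynyl ketone delivers hydride and proton through the six-membered metal–ligand bifunctional transition state; the (R,R)-catalyst is chosen because the (S,S)-catalyst is known to give (S)-alk-1-yn-3-ols, so the (R)-carbinol centre is set here under catalyst control while the C≡C and C=C bonds are untouched.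

**Step 12**
Reactants: 22 (R)-6-methyl-1-(trimethylsilyl)hept-5-en-1-yn-3-ol
Product: 23 (R)-6-methylhept-5-en-1-yn-3-ol
Conditions: K2CO3 (cat.), MeOH, 0 °C to rt
Reagents that add atoms: none
Why: Methoxide-mediated protodesilylation of the alkynylsilane cleaves only the C–Si bond and frees the terminal alkyne without touching the stereocentre.

**Step 13**
Reactants: 23 (R)-6-methylhept-5-en-1-yn-3-ol; 15 3,4-dimethylpent-3-enoic acid
Product: 24 (R)-6-methylhept-5-en-1-yn-3-yl 3,4-dimethylpent-3-enoate
Conditions: DCC, DMAP (cat.), CH2Cl2, 0 °C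
Reagents that add atoms: none
Why: Steglich esterification acylates the alcohol oxygen without breaking any bond to the stereocentre, so the (R) configuration is retained, and catalytic DMAP at 0 °C limits migration of the β,γ-double bond of the acyl group.

**Step 14**
Reactants: 10 chloro(dimethylglyoxime)(pyridine)[3,6-bis(tert-butyldimethylsilyloxy)phthaloyl]cobalt; 24 (R)-6-methylhept-5-en-1-yn-3-yl 3,4-dimethylpent-3-enoate
Product: 26 (R)-1-[5,8-bis(tert-butyldimethylsilyloxy)-1,4-dioxo-1,4-dihydronaphthalen-2-yl]-4-methylpent-3-enyl 3,4-dimethylpent-3-enoate, via seven-membered acyl(vinyl)cobaltacycle 25 (not isolated)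
Conditions: CoCl2·6H2O, ClCH2CH2Cl, 80 °C
Reagents that add atoms: none
Why: The Lewis acid CoCl2·6H2O takes pyridine from the octahedral trivalent-cobalt complex 10, the terminal alkyne of 24 binds at the vacant site and inserts into one Co–acyl bond to give the seven-membered acyl(vinyl)cobaltacycle 25 (first C–C bond), and reductive elimination of the vinyl and the remaining acyl carbon makes the second C–C bond and releases the quinone and monovalent cobalt. The closest known reaction type is the synthesis of 1,4-naphthoquinones from phthaloylcobalt dimethylglyoxime complexes and alkynes, which is established for terminal and heteroatom-functionalised alkynes. The quinone ring is closed as a six-membered carbocycle in a metal-templated formal [4+2] annulation of the four-carbon phthaloyl unit (C1, C8a, C4a, C4) with the two alkyne carbons (C2, C3), the actual ring closure being the C–C reductive elimination from the seven-membered metallacycle. No stereocentre is formed, and the (R)-carbinol carbon of 24 lies outside every bond made or broken and is not epimerisable under these non-basic conditions, so it should be carried into 26 unchanged. The step needs chemoselectivity for the alkyne over the two alkenes, which the far better π-acceptor alkyne secures at the electron-poor acylcobalt centre, and it needs no regioselectivity because the 3,6-disilyloxyphthaloyl unit has a mirror plane through cobalt, so both insertion orientations (25 or its regioisomer) converge on 26.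

**Step 15**
Reactants: 26 (R)-1-[5,8-bis(tert-butyldimethylsilyloxy)-1,4-dioxo-1,4-dihydronaphthalen-2-yl]-4-methylpent-3-enyl 3,4-dimethylpent-3-enoate
Product: 27 (R)-1-(5,8-dihydroxy-1,4-dioxo-1,4-dihydronaphthalen-2-yl)-4-methylpent-3-enyl 3,4-dimethylpent-3-enoate
Conditions: HF·pyridine, pyridine/THF, 0 °C
Reagents that add atoms: none
Why: Fluoride cleavage of the two aryl silyl ethers, made labile by the peri carbonyl groups, under buffered and slightly acidic conditions should leave the allylic-type ester, both alkenes and the stereocentre untouched and give the hydrogen-bonded naphthazarin.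

**Compound list**
1 | 2-bromo-1,4-dimethoxybenzene | COc1ccc(OC)c(Br)c1 | starting material
2 | 1,1-diethoxyethene | C=C(OCC)OCC | starting material
3 | 3,6-dimethoxybenzyne | COC1=CC=C(OC)C#C1 | intermediate (not isolated)
4 | 7,7-diethoxy-2,5-dimethoxybicyclo[4.2.0]octa-1,3,5-triene | CCOC1(OCC)Cc2c(OC)ccc(OC)c21 | intermediate
5 | 8,8-dibromo-7,7-diethoxy-2,5-dimethoxybicyclo[4.2.0]octa-1,3,5-triene | CCOC1(OCC)C(Br)(Br)c2c(OC)ccc(OC)c21 | intermediate
6 | 3,6-dimethoxybenzocyclobutene-1,2-dione | COc1ccc(OC)c2c1C(=O)C2=O | intermediate
7 | 3,6-dihydroxybenzocyclobutene-1,2-dione | Oc1ccc(O)c2c1C(=O)C2=O | intermediate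
8 | 3,6-bis(tert-butyldimethylsilyloxy)benzocyclobutene-1,2-dione | CC(C)(C)[Si](C)(C)Oc1ccc(O[Si](C)(C)C(C)(C)C)c2c1C(=O)C2=O | intermediate
9 | chlorobis(triphenylphosphine)[3,6-bis(tert-butyldimethylsilyloxy)phthaloyl]cobalt, five-membered cobaltacycle | CC(C)(C)[Si](C)(C)Oc1ccc(O[Si](C)(C)C(C)(C)C)c2c1C(=O)[Co-2](Cl)([P+](c1ccccc1)(c1ccccc1)c1ccccc1)([P+](c1ccccc1)(c1ccccc1)c1ccccc1)C2=O | intermediate (not isolated)
10 | chloro(dimethylglyoxime)(pyridine)[3,6-bis(tert-butyldimethylsilyloxy)phthaloyl]cobalt | CC1=[N+](O)[Co-3]2(Cl)([n+]3ccccc3)([N+](O)=C1C)C(=O)c1c(O[Si](C)(C)C(C)(C)C)ccc(O[Si](C)(C)C(C)(C)C)c1C2=O | intermediate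
11 | 2-bromo-3-methylbut-2-ene | CC(C)=C(C)Br | starting material
12 | oxirane | C1CO1 | starting material
13 | (3-methylbut-2-en-2-yl)magnesium bromide | CC(C)=C(C)[Mg]Br | intermediate (not isolated)
14 | 3,4-dimethylpent-3-en-1-ol | CC(C)=C(C)CCO | intermediate
15 | 3,4-dimethylpent-3-enoic acid | CC(C)=C(C)CC(=O)O | intermediate
16 | 4-methylpent-3-enoic acid | CC(C)=CCC(=O)O | starting material
17 | 1-(4-methylpent-3-enoyl)imidazole | CC(C)=CCC(=O)n1ccnc1 | intermediate (not isolated)
18 | N-methoxy-N,4-dimethylpent-3-enamide | CC(C)=CCC(=O)N(C)OC | intermediate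
19 | ethynyltrimethylsilane | C#C[Si](C)(C)C | starting material
20 | lithium (trimethylsilyl)acetylide | [Li]C#C[Si](C)(C)C | intermediate (not isolated)
21 | 6-methyl-1-(trimethylsilyl)hept-5-en-1-yn-3-one | CC(C)=CCC(=O)C#C[Si](C)(C)C | intermediate
22 | (R)-6-methyl-1-(trimethylsilyl)hept-5-en-1-yn-3-ol | CC(C)=CC[C@@H](O)C#C[Si](C)(C)C | intermediate
23 | (R)-6-methylhept-5-en-1-yn-3-ol | CC(C)=CC[C@@H](O)C#C | intermediate
24 | (R)-6-methylhept-5-en-1-yn-3-yl 3,4-dimethylpent-3-enoate | CC(C)=CC[C@@H](OC(=O)CC(C)=C(C)C)C#C | intermediate
25 | seven-membered acyl(vinyl)cobaltacycle (chloride and dimethylglyoxime on cobalt, acyl carbon joined to the former alkyne CH) | CC1=[N+](O)[Co-2]2(Cl)([N+](O)=C1C)C(=O)c1c(O[Si](C)(C)C(C)(C)C)ccc(O[Si](C)(C)C(C)(C)C)c1C(=O)C=C2[C@@H](CC=C(C)C)OC(=O)CC(C)=C(C)C | intermediate (not isolated)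
26 | (R)-1-[5,8-bis(tert-butyldimethylsilyloxy)-1,4-dioxo-1,4-dihydronaphthalen-2-yl]-4-methylpent-3-enyl 3,4-dimethylpent-3-enoate | CC(C)=CC[C@@H](OC(=O)CC(C)=C(C)C)C1=CC(=O)c2c(O[Si](C)(C)C(C)(C)C)ccc(O[Si](C)(C)C(C)(C)C)c2C1=O | intermediate
27 | (R)-1-(5,8-dihydroxy-1,4-dioxo-1,4-dihydronaphthalen-2-yl)-4-methylpent-3-enyl 3,4-dimethylpent-3-enoate (CNP0163639.1) | CC(C)=CC[C@@H](OC(=O)CC(C)=C(C)C)C1=CC(=O)c2c(O)ccc(O)c2C1=O | target

Total step count: 15. Longest linear sequence: 8 steps (steps 1 to 6, 14 and 15, from 1).

**Steps most likely to fail**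

Step 14. The risk is loss of the acyloxy group, either by ionisation or by SN2′ displacement by liberated pyridine at the allylic-type C–O bond of the quinone once it has formed, or a sluggish alkyne insertion next to the ester. The fallback sets out from 23 and comes back at 27, and moves the esterification behind the ring construction. Compound 23 is silylated (Et3SiCl, imidazole, CH2Cl2) to (R)-triethyl[(6-methylhept-5-en-1-yn-3-yl)oxy]silane F1. F1 is annulated with 10 (CoCl2·6H2O, ClCH2CH2Cl, 80 °C) to (R)-5,8-bis(tert-butyldimethylsilyloxy)-2-[4-methyl-1-(triethylsilyloxy)pent-3-enyl]naphthalene-1,4-dione F2, which carries no ionisable ester. HF·pyridine removes all three silyl groups to give (R)-5,8-dihydroxy-2-(1-hydroxy-4-methylpent-3-enyl)naphthalene-1,4-dione F3. Steglich esterification (DCC, cat. DMAP) of its only non-chelated hydroxyl with 15 then gives 27.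

Step 2. The risk is ionic bromination of the electron-rich dimethoxyarene ring in competition with the radical benzylic bromination, and an incomplete second bromination. The fallback sets out from 1 and comes back at 6, and brings the second oxygen in with the cycloaddition partner. Methyl (tert-butyldimethylsilyloxy)acetate is converted (lithium diisopropylamide, TBSCl, THF, −78 °C) into 1-methoxy-1,2-bis(tert-butyldimethylsilyloxy)ethene F4. Aryne 3, generated from 1 with lithium 2,2,6,6-tetramethylpiperidide at −78 °C, is trapped by F4 in a [2+2] cycloaddition to 2,5,7-trimethoxy-7,8-bis(tert-butyldimethylsilyloxy)bicyclo[4.2.0]octa-1,3,5-triene F5. Aqueous HF in MeCN cleaves the mixed silyl acetal and the silyl ether to give 8-hydroxy-2,5-dimethoxybicyclo[4.2.0]octa-1,3,5-trien-7-one F6. Dess–Martin oxidation of the benzylic α-hydroxy ketone gives 6.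

Step 11. The risk is migration of the β,γ-double bond of ynone 21 into conjugation through its doubly activated CH2 group before hydride transfer, with loss of material and of enantiomeric purity. The fallback sets out from 19 and comes back at 22, and avoids the ynone altogether. Acetylide 20 is formylated with DMF to 3-(trimethylsilyl)prop-2-ynal F7. Brown allylation at −78 °C with the B-allyldiisopinocampheylborane made from (+)-Ipc2BOMe (the reagent derived from (−)-α-pinene) and allylmagnesium bromide should give (R)-1-(trimethylsilyl)hex-5-en-1-yn-3-ol F8. Re-face attack is expected, this being the reagent series opposite to the one that gives (S)-1-phenylbut-3-en-1-ol from benzaldehyde. Cross-metathesis of F8 with excess 2-methylbut-2-ene (second-generation Grubbs catalyst, RuCl2(=CHPh)(H2IMes)(PCy3), CH2Cl2, 40 °C) turns the vinyl group into the 2-methylprop-1-enyl terminus and gives 22.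

**Further compounds**
F1 | step 14 | (R)-triethyl[(6-methylhept-5-en-1-yn-3-yl)oxy]silane | CC(C)=CC[C@@H](O[Si](CC)(CC)CC)C#C
F2 | step 14 | (R)-5,8-bis(tert-butyldimethylsilyloxy)-2-[4-methyl-1-(triethylsilyloxy)pent-3-enyl]naphthalene-1,4-dione | CC(C)=CC[C@@H](O[Si](CC)(CC)CC)C1=CC(=O)c2c(O[Si](C)(C)C(C)(C)C)ccc(O[Si](C)(C)C(C)(C)C)c2C1=O
F3 | step 14 | (R)-5,8-dihydroxy-2-(1-hydroxy-4-methylpent-3-enyl)naphthalene-1,4-dione | CC(C)=CC[C@@H](O)C1=CC(=O)c2c(O)ccc(O)c2C1=O
F4 | step 2 | 1-methoxy-1,2-bis(tert-butyldimethylsilyloxy)ethene | COC(O[Si](C)(C)C(C)(C)C)=CO[Si](C)(C)C(C)(C)C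
F5 | step 2 | 2,5,7-trimethoxy-7,8-bis(tert-butyldimethylsilyloxy)bicyclo[4.2.0]octa-1,3,5-triene (mixture of stereoisomers) | COc1ccc(OC)c2c1C(O[Si](C)(C)C(C)(C)C)C2(OC)O[Si](C)(C)C(C)(C)C
F6 | step 2 | 8-hydroxy-2,5-dimethoxybicyclo[4.2.0]octa-1,3,5-trien-7-one (racemic) | COc1ccc(OC)c2c1C(O)C2=O
F7 | step 11 | 3-(trimethylsilyl)prop-2-ynal | C[Si](C)(C)C#CC=O
F8 | step 11 | (R)-1-(trimethylsilyl)hex-5-en-1-yn-3-ol | C=CC[C@@H](O)C#C[Si](C)(C)C
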